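## Structural features

Yezoquinolide is a linear tetraprenyl (C20) chain ending in a 2-methyl-1,4-benzoquinone, with the chain at C6 so that one C=O lies between CH3 and the chain. The chain is interrupted by one five-membered ring, an α,β-unsaturated γ-lactone, numbered here O1, C2 (C=O), C3, C4, C5, and these numbers are kept for all furan precursors. C3 carries a 4-methylpent-3-enyl group, C4 carries H, and C5 carries a CH2 that leads through two E-trisubstituted alkenes (1,5-related) to the quinone CH2. C5 (R) is the only stereocentre, so no neighbouring centre can relay or correct it. The fragile groups are the quinone (oxidant, Michael acceptor at its two free CH positions, base-sensitive), the two doubly activated CH2 groups, and above all C5–H, the vinylogous α-hydrogen of the lactone, which base removes with racemisation. The real difficulty is C5: it must be made as one enantiomer between the ring alkene and a skipped chain alkene, where the classical C4–C5 and C5–O constructions need an isomerisation-prone β,γ-unsaturated aldehyde, and it must then survive to the end. The key step exploits the fact that the ring O1–C2–C3–C4–C5 is one proton away from an aromatic furan: loss of H from C3 of the furan-2(3H)-one tautomer, or from C5 of the furan-2(5H)-one, gives the same planar, achiral furan-2-olate. The lability of C5–H thus becomes the means of control, since C5 is set by face-selective return of a proton and everything before that point is chemistry of a flat 2,4-dialkylfuran.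

## Logic of the disconnections

**20 ⇒ 19.**
- Cut: the two quinone C=O groups are traced back to two aryl C–OCH3 groups.
- Reason: the quinone would not survive organolithiums, iridium boryl species or amine catalysts, all of which the route needs.
- Gain: the western end is an inert arene through the whole sequence.
- Demand: the last step must be a fast, acidic one-electron oxidation that spares three trisubstituted alkenes and never exposes C5–H to base.

**19 ⇒ 17 (key disconnection, through 18).**
- Cut: the C5–H σ-bond. The ring π-bond goes back from C3=C4 to C4=C5 and a hydrogen returns to C3.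
- Reason: C5–H is the bond whose lability threatens the target, so it is formed as late and as mildly as possible.
- Gain: the only stereocentre disappears. 17 may be racemic at C3 because both enantiomers pass through planar 18. 17 also has the oxidation level of a hydroxylated furan, so both ring–chain bonds become aromatic substitution problems.
- Demand: the catalyst must tell the two faces of C5 in 18 apart, the γ-protonation must be the irreversible exit, and 19 must not be deprotonated again.
- In one sentence: racemic 17, made by C–H oxidation of flat 14, is funnelled through achiral 18 into 19 by a catalytic asymmetric 1,3-proton shift.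

**17 ⇒ 14 (through 16 and 15).**
- Cut: the C2–O bond of the future carbonyl group.
- Reason: C2–H is the only α-C–H left on the furan ring of 14.
- Gain: the lactone becomes an unfunctionalised, robust aromatic ring.
- Demand: the C–H functionalisation must ignore three alkenes, two activated CH2 groups and the arene. The oxidation must stay near neutral so that 16 ketonises at C3 and 17 is not carried on to the racemic conjugated isomer.

**14 ⇒ 12 + 8 (through 13).**
- Cut: the σ-bond between ring C5 and the chain CH2.
- Reason: this is the junction of the two halves. It is furylic on one side and allylic on the other, so it polarises naturally as furyl anion plus allylic halide and needs no β,γ-unsaturated aldehyde.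
- Gain: the C29 skeleton of 14 falls into a C10 and a C19 fragment.
- Demand: metalation of 12 at C5–H and not at C2–H, and SN2 rather than SN2′ attack on 8.

**12 ⇒ 9 + 10 (through 11).**
- Cut: the C3–CH2 bond.
- Reason: a halogen at C3 fixes the position of the side chain.
- Gain: two purchasable fragments.
- Demand: an sp2–sp3 coupling without β-hydride elimination.

**8 ⇒ 7 ⇒ 6.**
- Cut: the terminal C–Br bond, then the terminal C–O bond.
- Reason: the chain terminus of 6 is an isopropylidene group whose E-methyl group can be addressed selectively.
- Gain: the chain becomes an unfunctionalised C10 unit with its internal E-alkene already in place.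
- Demand: the oxidation must choose the terminal alkene and its E-methyl group, which also defines the second E-alkene.

**6 ⇒ 3 + 4 (through 5).**
- Cut: the aryl–CH2 bond.
- Reason: it is benzylic and allylic, formed as aryl anion plus allylic halide.
- Gain: a simple arene and a purchasable C10 bromide.
- Demand: regiodefined generation of the aryl anion, hence a bromide in 3.

**3 ⇒ 2 ⇒ 1.**
- Cut: one O–CH3 bond, then the C–Br bond.
- Reason: the free OH of 1 directs bromine to the single open ortho position.
- Gain: a commercial phenol.
- Demand: bromination without oxidation of the electron-rich ring.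

## Other disconnections considered

**Alternative 1:** (the first plan that comes to mind)
- Cut: C3=C4 by ring-closing metathesis and O1–C2 by acylation.
- Forward: 8 is homologated by one carbon to the β,γ-unsaturated aldehyde A1. Asymmetric vinyl addition gives the allylic alcohol A2. Esterification with the acrylic acid A3 gives the diene ester A4, and ruthenium-catalysed ring closure gives 19.
- Grounds for preferring the chosen plan:
  - The CH2 of A1 lies between CHO and C(CH3)=CH and tends to slip into conjugation under the basic or Lewis-acidic conditions of carbonyl addition.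
  - C5 is set early and must pass as an allylic ester through ruthenium carbene and hydride species.
  - The closure must form an electron-poor trisubstituted alkene from a 1,1-disubstituted acrylate in a molecule with three further alkenes.
  - From 8 it takes five steps plus the preparation of A3, against three steps (7, 8, 9) plus one.

**Alternative 2:**
- Cut: C4–C5 and C2–C3 (alkyne + aldehyde + CO).
- Forward: asymmetric addition of the terminal alkyne A5 to A1 gives the propargylic alcohol A6. Hydroxyl-directed trans-hydroalumination/iodination gives the (Z)-iodoalkenol A7, and the key step is its palladium-catalysed carbonylative lactonisation to 19.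
- Grounds for preferring the chosen plan:
  - The configuration again rests on an addition to the enolisable, isomerisable A1, here in the presence of amine base and zinc salts.
  - The hydride reagent and iodine must respect a tetraene.
  - The sequence from 8 is five steps plus one for A5, so the longest line grows by two steps.

**Alternative 3:**
- Cut: C4–C5 and O1–C2 in one (3+2) annulation driven by strain release.
- Forward: a phosphine opens the cyclopropenone A8 to a ketenyl ylide. Its carbon attacks A1, the alkoxide closes on the ketene, and loss of the phosphine gives the skeleton of 19 in one operation.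
- Grounds for preferring the chosen plan:
  - This is the most convergent idea, but the reaction type offers no established control of C5, so the configuration would rest on an untested chiral phosphine.
  - The ylide is a base and A1 is an unusually acidic aldehyde.
  - A8 cannot come from A5 by dihalocarbene addition, because the trisubstituted alkene is the better carbene acceptor, so a three-step cyclopropenone-acetal route is needed.
  - With the two homologation steps to A1 the total is higher than in the chosen plan.

Key step: step 9

Assumption: the 6′-OH catalyst is used as whichever pseudoenantiomer delivers the proton to the Si face of C5. The sense would be fixed on a simple 3,5-dialkylfuran-2(3H)-one, and the quinidine- and quinine-derived forms are equally available, with nothing else in the route depending on the choice.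

## Steps

Step 1
Reactants: 1 4-methoxy-2-methylphenol
Product: 2 2-bromo-4-methoxy-6-methylphenol
Conditions: NBS, CH2Cl2, 0 °C, dark
Reagents that add atoms: N-bromosuccinimide, O=C1CCC(=O)N1Br
Why: Electrophilic aromatic bromination; the free OH is the strongest director, its para position carries OMe and one ortho position CH3, so only C6 is open, and cold anhydrous conditions keep the p-methoxyphenol from being oxidised.

Step 2
Reactants: 2 2-bromo-4-methoxy-6-methylphenol
Product: 3 1-bromo-2,5-dimethoxy-3-methylbenzene
Conditions: MeI, K2CO3, acetone, reflux
Reagents that add atoms: iodomethane, CI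
Why: Williamson ether synthesis on an acidic phenol; the aryl bromide is inert to these conditions.

Step 3
Reactants: 3 1-bromo-2,5-dimethoxy-3-methylbenzene; 4 geranyl bromide
Product: 6 1-[(2E)-3,7-dimethylocta-2,6-dien-1-yl]-2,5-dimethoxy-3-methylbenzene, via aryllithium 5 (not isolated)
Conditions: n-BuLi, THF, −78 °C; then 4, −78 °C → 0 °C
Reagents that add atoms: none
Why: Bromine–lithium exchange outruns any deprotonation at −78 °C, and the aryllithium displaces the primary allylic bromide in an SN2 allylation; the alkene is not part of the reacting centre, so its E geometry is carried over from 4.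

Step 4
Reactants: 6 1-[(2E)-3,7-dimethylocta-2,6-dien-1-yl]-2,5-dimethoxy-3-methylbenzene
Product: 7 (2E,6E)-8-(2,5-dimethoxy-3-methylphenyl)-2,6-dimethylocta-2,6-dien-1-ol
Conditions: SeO2 (cat.), t-BuOOH, salicylic acid (cat.), CH2Cl2, 0 °C → rt
Reagents that add atoms: tert-butyl hydroperoxide, CC(C)(C)OO
Why: Riley-type allylic oxidation (ene reaction, then [2,3]-sigmatropic shift of the allylseleninic acid) run catalytically in selenium; the terminal isopropylidene alkene is the most accessible and electron-rich, and the cyclic transition states place oxygen on the methyl group trans to the chain, which should give the E-allylic alcohol.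

Step 5
Reactants: 7 (2E,6E)-8-(2,5-dimethoxy-3-methylphenyl)-2,6-dimethylocta-2,6-dien-1-ol
Product: 8 1-[(2E,6E)-8-bromo-3,7-dimethylocta-2,6-dien-1-yl]-2,5-dimethoxy-3-methylbenzene
Conditions: CBr4, PPh3, CH2Cl2, 0 °C
Reagents that add atoms: carbon tetrabromide, BrC(Br)(Br)Br
Why: Appel reaction; SN2 displacement of the oxyphosphonium group at a primary allylic carbon under neutral conditions, without allylic transposition or loss of geometry; 8 is used without storage.

Step 6
Reactants: 9 3-bromofuran; 10 5-bromo-2-methylpent-2-ene
Product: 12 perillene [3-(4-methylpent-3-en-1-yl)furan], via homoprenyl Grignard reagent 11 (not isolated)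
Conditions: 10, Mg, THF, rt → 40 °C; then 9, NiCl2(dppp) (cat.), Et2O/THF, reflux
Reagents that add atoms: none
Why: Kumada–Corriu coupling of a primary alkyl Grignard reagent with a heteroaryl bromide; the chelating diphosphine suppresses β-hydride elimination, and the halogen fixes the side chain at C3 without any regiochemical question.

Step 7
Reactants: 12 perillene; 8 1-[(2E,6E)-8-bromo-3,7-dimethylocta-2,6-dien-1-yl]-2,5-dimethoxy-3-methylbenzene
Product: 14 2-[(2E,6E)-8-(2,5-dimethoxy-3-methylphenyl)-2,6-dimethylocta-2,6-dien-1-yl]-4-(4-methylpent-3-en-1-yl)furan, via C5-lithiated perillene 13 (not isolated)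
Conditions: s-BuLi, TMEDA, THF, −78 → −30 °C; then 8, THF, −78 °C → rt
Reagents that add atoms: none
Why: α-Lithiation of a furan followed by SN2 allylation; both α-positions are activated by O1, but C2–H is shielded and slightly deactivated by the neighbouring alkyl group, so a bulky base should take C5–H. The primary allylic bromide reacts at its CH2 and keeps its E geometry.

Step 8
Reactants: 14 2-[(2E,6E)-8-(2,5-dimethoxy-3-methylphenyl)-2,6-dimethylocta-2,6-dien-1-yl]-4-(4-methylpent-3-en-1-yl)furan
Product: 17 rac-5-[(2E,6E)-8-(2,5-dimethoxy-3-methylphenyl)-2,6-dimethylocta-2,6-dien-1-yl]-3-(4-methylpent-3-en-1-yl)furan-2(3H)-one, via pinacol furylboronate 15 (not isolated), via 2-hydroxyfuran tautomer 16 (not isolated)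
Conditions: [Ir(OMe)(cod)]2 (cat.), dtbpy (cat.), B2pin2, MTBE, 50 °C; then 30 % H2O2, phosphate buffer pH 7–8, THF, 0 °C
Reagents that add atoms: hydrogen peroxide, OO
Why: Iridium-catalysed C–H borylation of a five-membered heteroarene α to the heteroatom, then oxidation of the C–B bond; C2–H is the only candidate, because C4–H and both arene C–H bonds are flanked by two substituents and trisubstituted alkenes are inert to the catalyst. The 2-hydroxyfuran 16 should ketonise kinetically at C3, the dienol carbon of highest electron density, and the near-neutral medium should leave 17 as the deconjugated tautomer; its C3 centre is racemic and is erased in step 9.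

Step 9
Reactants: 17 rac-5-[(2E,6E)-8-(2,5-dimethoxy-3-methylphenyl)-2,6-dimethylocta-2,6-dien-1-yl]-3-(4-methylpent-3-en-1-yl)furan-2(3H)-one
Product: 19 (5R)-5-[(2E,6E)-8-(2,5-dimethoxy-3-methylphenyl)-2,6-dimethylocta-2,6-dien-1-yl]-3-(4-methylpent-3-en-1-yl)furan-2(5H)-one, via achiral furan-2-olate ion pair 18 (not isolated)
Conditions: 9-O-aryl cupreidine or 9-O-aryl cupreine (free 6′-OH, 10 mol %, using the pseudoenantiomer that gives the (5R) product), CH2Cl2, −20 °C
Reagents that add atoms: none
Why: The known reaction type is the enantioselective olefin isomerisation of β,γ-unsaturated butenolides by proton-transfer catalysis with a bifunctional 6′-OH cinchona alkaloid. The quinuclidine nitrogen removes the acidic C3–H of either enantiomer of 17 and gives the planar, achiral, aromatic furan-2-olate 18, held as a contact ion pair by the ammonium N–H and the 6′-OH; reprotonation at C3 is fast and reversible, so C3 racemises continuously and both enantiomers drain through the same intermediate (stereoconvergence). The slower, product- and stereo-determining event is delivery of the ammonium proton to C5; no ring is closed, only the C5–H bond forms and the ring alkene moves from C4=C5 to C3=C4. C5 is controlled by the catalyst alone: with the olate oxygen anchored by the 6′-OH, the N–H lies over one face of the ring, and delivery to the Si face of C5 (O1 > C4 > CH2) gives R. The step needs γ- over α-protonation, and the substrate secures this thermodynamically, since 19 gains conjugation with C2=O and, thanks to the C3 side chain, a trisubstituted C3=C4 bond, so α-protonation is only a reversible dead end. It also needs 19 not to be deprotonated again: C5–H of the conjugated lactone should be kinetically far less acidic towards a tertiary amine at −20 °C than C3–H of the higher-energy 17, and the reaction is stopped at full conversion. The CH2 groups of the chain and the alkenes are far too weakly acidic for an amine base, so no migration into the chain is expected.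

Step 10
Reactants: 19 (5R)-5-[(2E,6E)-8-(2,5-dimethoxy-3-methylphenyl)-2,6-dimethylocta-2,6-dien-1-yl]-3-(4-methylpent-3-en-1-yl)furan-2(5H)-one
Product: 20 yezoquinolide
Conditions: (NH4)2Ce(NO3)6, MeCN/H2O, 0 °C
Reagents that add atoms: water, O
Why: Cerium(IV) oxidative demethylation of a 1,4-dimethoxyarene (two one-electron oxidations, ipso attack of water, loss of methanol); the dialkyl-dimethoxyarene is far easier to oxidise than isolated trisubstituted alkenes or the lactone. The medium is acidic and the reaction short, so C5–H is never exposed to base and the R configuration is kept.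

## Compound list

1 | 4-methoxy-2-methylphenol | COc1ccc(O)c(C)c1 | starting material
2 | 2-bromo-4-methoxy-6-methylphenol | COc1cc(C)c(O)c(Br)c1 | intermediate
3 | 1-bromo-2,5-dimethoxy-3-methylbenzene | COc1cc(C)c(OC)c(Br)c1 | intermediate
4 | geranyl bromide, (2E)-1-bromo-3,7-dimethylocta-2,6-diene | CC(C)=CCC/C(C)=C/CBr | starting material
5 | (2,5-dimethoxy-3-methylphenyl)lithium | [Li]c1cc(OC)cc(C)c1OC | intermediate
6 | 1-[(2E)-3,7-dimethylocta-2,6-dien-1-yl]-2,5-dimethoxy-3-methylbenzene | CC(C)=CCC/C(C)=C/Cc1cc(OC)cc(C)c1OC | intermediate
7 | (2E,6E)-8-(2,5-dimethoxy-3-methylphenyl)-2,6-dimethylocta-2,6-dien-1-ol | OC/C(C)=C/CC/C(C)=C/Cc1cc(OC)cc(C)c1OC | intermediate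
8 | 1-[(2E,6E)-8-bromo-3,7-dimethylocta-2,6-dien-1-yl]-2,5-dimethoxy-3-methylbenzene | BrC/C(C)=C/CC/C(C)=C/Cc1cc(OC)cc(C)c1OC | intermediate
9 | 3-bromofuran | Brc1ccoc1 | starting material
10 | 5-bromo-2-methylpent-2-ene | CC(C)=CCCBr | starting material
11 | (4-methylpent-3-en-1-yl)magnesium bromide | CC(C)=CCC[Mg]Br | intermediate
12 | perillene, 3-(4-methylpent-3-en-1-yl)furan | CC(C)=CCCc1ccoc1 | intermediate
13 | [4-(4-methylpent-3-en-1-yl)furan-2-yl]lithium | [Li]c1cc(CCC=C(C)C)co1 | intermediate
14 | 2-[(2E,6E)-8-(2,5-dimethoxy-3-methylphenyl)-2,6-dimethylocta-2,6-dien-1-yl]-4-(4-methylpent-3-en-1-yl)furan | CC(C)=CCCc1coc(C/C(C)=C/CC/C(C)=C/Cc2cc(OC)cc(C)c2OC)c1 | intermediate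
15 | 2-{5-[(2E,6E)-8-(2,5-dimethoxy-3-methylphenyl)-2,6-dimethylocta-2,6-dien-1-yl]-3-(4-methylpent-3-en-1-yl)furan-2-yl}-4,4,5,5-tetramethyl-1,3,2-dioxaborolane | CC(C)=CCCc1cc(C/C(C)=C/CC/C(C)=C/Cc2cc(OC)cc(C)c2OC)oc1B1OC(C)(C)C(C)(C)O1 | intermediate
16 | 5-[(2E,6E)-8-(2,5-dimethoxy-3-methylphenyl)-2,6-dimethylocta-2,6-dien-1-yl]-3-(4-methylpent-3-en-1-yl)furan-2-ol | CC(C)=CCCc1cc(C/C(C)=C/CC/C(C)=C/Cc2cc(OC)cc(C)c2OC)oc1O | intermediate
17 | rac-5-[(2E,6E)-8-(2,5-dimethoxy-3-methylphenyl)-2,6-dimethylocta-2,6-dien-1-yl]-3-(4-methylpent-3-en-1-yl)furan-2(3H)-one | CC(C)=CCCC1C=C(C/C(C)=C/CC/C(C)=C/Cc2cc(OC)cc(C)c2OC)OC1=O | intermediate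
18 | 5-[(2E,6E)-8-(2,5-dimethoxy-3-methylphenyl)-2,6-dimethylocta-2,6-dien-1-yl]-3-(4-methylpent-3-en-1-yl)furan-2-olate (ion pair with the protonated catalyst) | CC(C)=CCCc1cc(C/C(C)=C/CC/C(C)=C/Cc2cc(OC)cc(C)c2OC)oc1[O-] | intermediate
19 | (5R)-5-[(2E,6E)-8-(2,5-dimethoxy-3-methylphenyl)-2,6-dimethylocta-2,6-dien-1-yl]-3-(4-methylpent-3-en-1-yl)furan-2(5H)-one | CC(C)=CCCC1=C[C@@H](C/C(C)=C/CC/C(C)=C/Cc2cc(OC)cc(C)c2OC)OC1=O | intermediate
20 | yezoquinolide, 2-methyl-6-{(2E,6E)-3,7-dimethyl-8-[(2R)-4-(4-methylpent-3-en-1-yl)-5-oxo-2,5-dihydrofuran-2-yl]octa-2,6-dien-1-yl}cyclohexa-2,5-diene-1,4-dione | CC(C)=CCCC1=C[C@@H](C/C(C)=C/CC/C(C)=C/CC2=CC(=O)C=C(C)C2=O)OC1=O | target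

## Step count and least certain steps

Total step count: 10. Longest linear sequence: 9 steps (1 → 2 → 3 → 6 → 7 → 8 → 14 → 17 → 19 → 20, that is steps 1–5 and 7–10). Step 6 is a one-step side branch.

**Step 9 (key step).**
- Most likely failure: insufficient facial discrimination in the protonation of C5, or slow erosion by renewed deprotonation of the product.
- Reason: the C3 side chain sits next to the olate oxygen where the catalyst binds, and the C5 substituent is a flexible chain that offers little steric contrast. Any conjugated isomer carried over from step 8 would also dilute the enantiomeric purity.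
- Fallback (sets out from 17, comes back at 19): the asymmetric catalysis is replaced by resolution with recycling. An achiral tertiary amine (Et3N, CH2Cl2, rt) isomerises 17 to the racemic butenolide F1, and chromatography on a chiral stationary phase gives 19. The unwanted (5S)-butenolide F2 is returned to F1 by the same amine through 18 and separated again, so the lability of C5–H allows the whole material to be converted in cycles.

**Step 8.**
- Most likely failure: sluggish borylation at C2–H next to the C3 chain, protodeboronation of the electron-rich furylboronate, or partial ketonisation of 16 at C5 and base-induced drift of 17 to the racemic conjugated tautomer during oxidation and work-up.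
- Fallback (sets out from 8, comes back at 17): the ring oxygen is brought in before the coupling and the C3 chain after it.
  - Commercial furan-2(5H)-one is silylated (TIPSOTf, Et3N) to 2-(triisopropylsilyloxy)furan F3.
  - C5-lithiation (s-BuLi, TMEDA, THF) and alkylation with 8 give the 5-alkyl-2-silyloxyfuran F4.
  - Fluoride with acetic acid (TBAF, AcOH, THF, −78 °C) releases the 5-alkylfuran-2(3H)-one F5.
  - Deprotonation (LDA, THF/DMPU, −78 °C) and C3-alkylation with 10 give 17.
  - Tautomer control is no longer needed, because both tautomers of F5 converge on the same furanolate on deprotonation, and C–C bond formation at C3 locks the alkene at C4=C5.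

**Step 7.**
- Most likely failure: incomplete regioselection between C5–H and C2–H in the lithiation of 12, because both are α to O1 and differ only by the neighbouring alkyl group. Halogen–metal exchange with 8 and homocoupling are also possible.
- Fallback (sets out from 12, comes back at 14): deprotonation is replaced by a sterically governed C–H borylation and a cross-coupling. [Ir(OMe)(cod)]2/dtbpy with B2pin2 gives the C5-borylated perillene F6, and Suzuki–Miyaura allylation with 8 (Pd(0), K3PO4, THF/H2O) at the unhindered CH2 terminus of the π-allyl intermediate gives 14.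

**Step 4.**
- Most likely failure: over-oxidation to the enal and competing attack at the internal alkene or at the aryl–CH2–CH= position, because all are allylic and the selectivity is only steric and electronic.
- Fallback (sets out from 6, comes back at 7): C–H oxidation is replaced by alkene exchange. Cross-metathesis of the terminal isopropylidene group with methacrolein (second-generation ruthenium NHC catalyst, CH2Cl2, reflux) gives the (E)-enal F7, the more hindered internal alkene being left behind. Luche reduction (NaBH4, CeCl3, MeOH, 0 °C) then gives 7.

## Further compounds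

F1 | step 9 | rac-5-[(2E,6E)-8-(2,5-dimethoxy-3-methylphenyl)-2,6-dimethylocta-2,6-dien-1-yl]-3-(4-methylpent-3-en-1-yl)furan-2(5H)-one | CC(C)=CCCC1=CC(C/C(C)=C/CC/C(C)=C/Cc2cc(OC)cc(C)c2OC)OC1=O
F2 | step 9 | (5S)-5-[(2E,6E)-8-(2,5-dimethoxy-3-methylphenyl)-2,6-dimethylocta-2,6-dien-1-yl]-3-(4-methylpent-3-en-1-yl)furan-2(5H)-one | CC(C)=CCCC1=C[C@H](C/C(C)=C/CC/C(C)=C/Cc2cc(OC)cc(C)c2OC)OC1=O
F3 | step 8 | 2-(triisopropylsilyloxy)furan | CC(C)[Si](Oc1ccco1)(C(C)C)C(C)C
F4 | step 8 | ({5-[(2E,6E)-8-(2,5-dimethoxy-3-methylphenyl)-2,6-dimethylocta-2,6-dien-1-yl]furan-2-yl}oxy)triisopropylsilane | CC(C)[Si](Oc1ccc(C/C(C)=C/CC/C(C)=C/Cc2cc(OC)cc(C)c2OC)o1)(C(C)C)C(C)C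
F5 | step 8 | 5-[(2E,6E)-8-(2,5-dimethoxy-3-methylphenyl)-2,6-dimethylocta-2,6-dien-1-yl]furan-2(3H)-one | O=C1CC=C(C/C(C)=C/CC/C(C)=C/Cc2cc(OC)cc(C)c2OC)O1
F6 | step 7 | 4,4,5,5-tetramethyl-2-[4-(4-methylpent-3-en-1-yl)furan-2-yl]-1,3,2-dioxaborolane | CC(C)=CCCc1coc(B2OC(C)(C)C(C)(C)O2)c1
F7 | step 4 | (2E,6E)-8-(2,5-dimethoxy-3-methylphenyl)-2,6-dimethylocta-2,6-dienal | O=C/C(C)=C/CC/C(C)=C/Cc1cc(OC)cc(C)c1OC
A1 | alternative 1 | (3E,7E)-9-(2,5-dimethoxy-3-methylphenyl)-3,7-dimethylnona-3,7-dienal | O=CC/C(C)=C/CC/C(C)=C/Cc1cc(OC)cc(C)c1OC
A2 | alternative 1 | (3R,5E,9E)-11-(2,5-dimethoxy-3-methylphenyl)-5,9-dimethylundeca-1,5,9-trien-3-ol | C=C[C@@H](C/C(C)=C/CC/C(C)=C/Cc1cc(OC)cc(C)c1OC)O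
A3 | alternative 1 | 6-methyl-2-methylidenehept-5-enoic acid | C=C(CCC=C(C)C)C(=O)O
A4 | alternative 1 | (3R,5E,9E)-11-(2,5-dimethoxy-3-methylphenyl)-5,9-dimethylundeca-1,5,9-trien-3-yl 6-methyl-2-methylidenehept-5-enoate | C=C[C@@H](C/C(C)=C/CC/C(C)=C/Cc1cc(OC)cc(C)c1OC)OC(=O)C(=C)CCC=C(C)C
A5 | alternative 2 | 6-methylhept-5-en-1-yne | C#CCCC=C(C)C
A6 | alternative 2 | (8R,10E,14E)-16-(2,5-dimethoxy-3-methylphenyl)-2,10,14-trimethylhexadeca-2,10,14-trien-6-yn-8-ol | CC(C)=CCCC#C[C@@H](C/C(C)=C/CC/C(C)=C/Cc1cc(OC)cc(C)c1OC)O
A7 | alternative 2 | (6Z,8R,10E,14E)-16-(2,5-dimethoxy-3-methylphenyl)-6-iodo-2,10,14-trimethylhexadeca-2,6,10,14-tetraen-8-ol | CC(C)=CCC/C(I)=C/[C@@H](C/C(C)=C/CC/C(C)=C/Cc1cc(OC)cc(C)c1OC)O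
A8 | alternative 3 | 2-(4-methylpent-3-en-1-yl)cycloprop-2-en-1-one | O=C1C=C1CCC=C(C)C
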